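**Retrosynthetic overview**
1. Target ← desilylation and allyl-to-prenyl cross-metathesis ← 8-allyl-2H-chromene ← one-carbon ring expansion (1,2-shift, then loss of H+) of a 3-(hydroxymethyl)-2,2-dimethyl-2,3-dihydrobenzofuran: the five-membered O-ring becomes the pyran ring.
2. Dihydrobenzofuran ← second Claisen rearrangement of a 4-O-(4-acetoxy-2-methylbut-2-enyl) ether to C5, then Markovnikov ring closure; the C3-allyl group (blocks C3, later prenyl) ← first Claisen rearrangement; bibenzyl ← lateral alkylation of methyl orsellinate.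
3. Ring order: both benzene rings are bought; the dihydrofuran ring is closed in step 8 and expanded to the pyran ring in step 9.
4. Enabling feature: in the dihydrofuran ring the exocyclic CH2–O carbon sits on C3, next to ring-fusion carbon C3a, which is para to the free phenol and ortho to the ring oxygen (a strong ipso donor). C2 is quaternary, so a 1,2-shift of either C3a or C2, followed by proton loss, can only give the 2,2-dimethyl-2H-chromene.

Key step: step 9

Remark: the target has no stereocentre. The dihydrobenzofuran intermediates are racemic at their single stereocentre, which is erased in the key step. The allylic bromide is drawn as the E isomer; its alkene geometry is lost in the second Claisen rearrangement.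

**Step 1**
Reactants: 1 methyl 2,4-dihydroxy-6-methylbenzoate; 2 allyl bromide
Product: 3 methyl 2-hydroxy-6-methyl-4-(prop-2-en-1-yloxy)benzoate
Conditions: K2CO3, acetone, 56 °C
Reagents that add atoms: allyl bromide (2), C=CCBr
Why: Williamson etherification; the C2 hydroxyl is hydrogen-bonded to the ester carbonyl, so only the C4 phenol should be alkylated.

**Step 2**
Reactants: 4 4-methylphenol; 5 chlorotriisopropylsilane
Product: 6 triisopropyl(4-methylphenoxy)silane
Conditions: imidazole, DMF, 23 °C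
Reagents that add atoms: chlorotriisopropylsilane (5), CC(C)[Si](Cl)(C(C)C)C(C)C
Why: imidazole-mediated O-silylation of a phenol; the bulky silyl ether should survive base, heat and mild acid later on.

**Step 3**
Reactants: 6 triisopropyl(4-methylphenoxy)silane; 7 N-bromosuccinimide
Product: 8 [4-(bromomethyl)phenoxy]triisopropylsilane
Conditions: AIBN (cat.), PhCF3, 80 °C
Reagents that add atoms: N-bromosuccinimide (7), O=C1CCC(=O)N1Br
Why: Wohl–Ziegler bromination; the benzylic methyl C–H is the weakest C–H bond in 6.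

**Step 4**
Reactants: 3 methyl 2-hydroxy-6-methyl-4-(prop-2-en-1-yloxy)benzoate; 8 [4-(bromomethyl)phenoxy]triisopropylsilane
Product: 10 methyl 2-hydroxy-4-(prop-2-en-1-yloxy)-6-{2-[4-(triisopropylsilyloxy)phenyl]ethyl}benzoate, via dilithium dianion 9 (not isolated)
Conditions: LiN(iPr)2 (2.3 equiv), THF, −78 °C; then 8, −78 to −40 °C; AcOH quench
Reagents that add atoms: [4-(bromomethyl)phenoxy]triisopropylsilane (8), BrCc1ccc(O[Si](C(C)C)(C(C)C)C(C)C)cc1
Why: lateral lithiation of an ortho-toluate; the methyl ortho to the ester is the most acidic C–H after the phenol, and the benzylic carbanion of the dianion should be alkylated at carbon by the benzylic bromide (SN2).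

**Step 5**
Reactants: 10 methyl 2-hydroxy-4-(prop-2-en-1-yloxy)-6-{2-[4-(triisopropylsilyloxy)phenyl]ethyl}benzoate
Product: 11 methyl 2,4-dihydroxy-3-(prop-2-en-1-yl)-6-{2-[4-(triisopropylsilyloxy)phenyl]ethyl}benzoate
Conditions: N,N-diethylaniline, 190 °C
Reagents that add atoms: none
Why: aromatic Claisen rearrangement ([3,3]); the allyl group should go to C3 between the two oxygens (bond fixation in the chelated salicylate, C5 flanked by the side chain), which blocks C3 for the next rearrangement.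

**Step 6**
Reactants: 12 isoprene; 7 N-bromosuccinimide; 13 acetic acid
Product: 14 (2E)-4-bromo-3-methylbut-2-en-1-yl acetate
Conditions: AcOH, 15 °C
Reagents that add atoms: N-bromosuccinimide (7), O=C1CCC(=O)N1Br; acetic acid (13), CC(O)=O
Why: bromo-acetoxylation of a 1,3-diene (1,4-addition through the allyl cation); the neopentyl-type 1,2-adduct formed alongside is inert in step 7.

**Step 7**
Reactants: 11 methyl 2,4-dihydroxy-3-(prop-2-en-1-yl)-6-{2-[4-(triisopropylsilyloxy)phenyl]ethyl}benzoate; 14 (2E)-4-bromo-3-methylbut-2-en-1-yl acetate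
Product: 15 methyl 4-{[(2E)-4-acetoxy-2-methylbut-2-en-1-yl]oxy}-2-hydroxy-3-(prop-2-en-1-yl)-6-{2-[4-(triisopropylsilyloxy)phenyl]ethyl}benzoate
Conditions: K2CO3, acetone, 50 °C
Reagents that add atoms: (2E)-4-bromo-3-methylbut-2-en-1-yl acetate (14), CC(=O)OC/C=C(C)/CBr
Why: Williamson etherification of the non-chelated C4 phenol with a primary allylic bromide (SN2).

**Step 8**
Reactants: 15 methyl 4-{[(2E)-4-acetoxy-2-methylbut-2-en-1-yl]oxy}-2-hydroxy-3-(prop-2-en-1-yl)-6-{2-[4-(triisopropylsilyloxy)phenyl]ethyl}benzoate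
Product: 18 methyl 6-hydroxy-3-(hydroxymethyl)-2,2-dimethyl-7-(prop-2-en-1-yl)-4-{2-[4-(triisopropylsilyloxy)phenyl]ethyl}-2,3-dihydro-1-benzofuran-5-carboxylate (racemic), via Claisen phenol 16 (not isolated), via cyclised acetate 17 (not isolated)
Conditions: 1,2-dichlorobenzene, 180 °C; then p-TsOH·H2O (10 mol%), 80 °C; then MeOH, 60 °C
Reagents that add atoms: none
Why: a second aromatic Claisen rearrangement delivers the C5 unit to the only free ortho position, acid then closes the dihydrofuran ring by Markovnikov 5-exo-trig hydroalkoxylation of the 1,1-disubstituted alkene (the monosubstituted allyl group should stay untouched), and acid-catalysed transesterification with methanol frees the primary alcohol; the new stereocentre is racemic and is erased in step 9.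

**Step 9**
Reactants: 18 methyl 6-hydroxy-3-(hydroxymethyl)-2,2-dimethyl-7-(prop-2-en-1-yl)-4-{2-[4-(triisopropylsilyloxy)phenyl]ethyl}-2,3-dihydro-1-benzofuran-5-carboxylate; 19 trifluoromethanesulfonic anhydride
Product: 21 methyl 7-hydroxy-2,2-dimethyl-8-(prop-2-en-1-yl)-5-{2-[4-(triisopropylsilyloxy)phenyl]ethyl}-2H-chromene-6-carboxylate, via primary triflate 20 (not isolated)
Conditions: Tf2O (1.1 equiv), 2,6-di-tert-butyl-4-methylpyridine (3 equiv), CH2Cl2, −78 to 23 °C
Reagents that add atoms: none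
Why: O-triflation of the primary, neopentyl-type alcohol gives 20, which should ionise with participation of the ring-fusion aryl carbon C3a (3-exo-tet ipso attack, a bridged phenonium ion that is the O-protonated spirocyclopropyl cyclohexadienone of the para C6–OH); collapse of the bridge at the ring carbon moves the aryl bond from C3 to the exocyclic carbon and so inserts that carbon into the furan ring, and loss of the benzylic proton (directly or after a 1,2-hydride shift to the doubly oxygen-stabilised benzylic cation) gives the C3=C4 alkene of the 2H-chromene. The closest known reaction type is the Wagner–Meerwein (neophyl-type) ring expansion of benzo-fused carbinols, such as fluoren-9-ylmethanol to phenanthrene and xanthen-9-ylmethanol to dibenz[b,f]oxepine. No ring is closed from an open chain: the six-membered pyran ring arises by one-carbon expansion of the five-membered dihydrofuran ring through a 1,2-shift. No stereocentre is created; the racemic C3 centre of 18 becomes sp2. The step needs aryl (or ring-alkyl) migration to win over a 1,2-hydride shift, and O-triflation of the alcohol to win over the phenol: the first is secured by the electron-rich ipso carbon (para OH, ortho ring O) and by the quaternary C2, which makes the alternative shift of C2 end in the same chromene, the second by the ester-chelated, doubly flanked C6–OH and the non-nucleophilic base at −78 °C.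

**Step 10**
Reactants: 21 methyl 7-hydroxy-2,2-dimethyl-8-(prop-2-en-1-yl)-5-{2-[4-(triisopropylsilyloxy)phenyl]ethyl}-2H-chromene-6-carboxylate; 22 2-methylbut-2-ene
Product: 23 methyl 7-hydroxy-2,2-dimethyl-8-(3-methylbut-2-en-1-yl)-5-{2-[4-(triisopropylsilyloxy)phenyl]ethyl}-2H-chromene-6-carboxylate
Conditions: second-generation Grubbs catalyst RuCl2(=CHPh)(PCy3)(H2IMes) (5 mol%), 2-methylbut-2-ene (excess), CH2Cl2, 40 °C
Reagents that add atoms: 2-methylbut-2-ene (22), CC=C(C)C
Why: olefin cross-metathesis of the terminal allyl group with excess 2-methylbut-2-ene; the hindered cis ring alkene next to the quaternary carbon should not react.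

**Step 11**
Reactants: 23 methyl 7-hydroxy-2,2-dimethyl-8-(3-methylbut-2-en-1-yl)-5-{2-[4-(triisopropylsilyloxy)phenyl]ethyl}-2H-chromene-6-carboxylate
Product: 24 methyl 7-hydroxy-5-[2-(4-hydroxyphenyl)ethyl]-2,2-dimethyl-8-(3-methylbut-2-en-1-yl)-2H-chromene-6-carboxylate
Conditions: Bu4NF, AcOH, THF, 0 °C
Reagents that add atoms: none
Why: fluoride cleavage of the aryl silyl ether under buffered conditions, which should leave the ester, the prenyl group and the chromene untouched.

**Compound list**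
1 | methyl 2,4-dihydroxy-6-methylbenzoate | COC(=O)c1c(C)cc(O)cc1O | starting material
2 | allyl bromide | C=CCBr | starting material
3 | methyl 2-hydroxy-6-methyl-4-(prop-2-en-1-yloxy)benzoate | COC(=O)c1c(C)cc(OCC=C)cc1O | intermediate
4 | 4-methylphenol | Cc1ccc(O)cc1 | starting material
5 | chlorotriisopropylsilane | CC(C)[Si](Cl)(C(C)C)C(C)C | starting material
6 | triisopropyl(4-methylphenoxy)silane | Cc1ccc(O[Si](C(C)C)(C(C)C)C(C)C)cc1 | intermediate
7 | N-bromosuccinimide | O=C1CCC(=O)N1Br | starting material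
8 | [4-(bromomethyl)phenoxy]triisopropylsilane | BrCc1ccc(O[Si](C(C)C)(C(C)C)C(C)C)cc1 | intermediate
9 | dilithium dianion of 3 (phenoxide and benzylic carbanion) | [Li+].[Li+].COC(=O)c1c([CH2-])cc(OCC=C)cc1[O-] | intermediate
10 | methyl 2-hydroxy-4-(prop-2-en-1-yloxy)-6-{2-[4-(triisopropylsilyloxy)phenyl]ethyl}benzoate | COC(=O)c1c(CCc2ccc(O[Si](C(C)C)(C(C)C)C(C)C)cc2)cc(OCC=C)cc1O | intermediate
11 | methyl 2,4-dihydroxy-3-(prop-2-en-1-yl)-6-{2-[4-(triisopropylsilyloxy)phenyl]ethyl}benzoate | COC(=O)c1c(CCc2ccc(O[Si](C(C)C)(C(C)C)C(C)C)cc2)cc(O)c(CC=C)c1O | intermediate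
12 | isoprene | C=CC(C)=C | starting material
13 | acetic acid | CC(O)=O | starting material
14 | (2E)-4-bromo-3-methylbut-2-en-1-yl acetate | CC(=O)OC/C=C(C)/CBr | intermediate
15 | methyl 4-{[(2E)-4-acetoxy-2-methylbut-2-en-1-yl]oxy}-2-hydroxy-3-(prop-2-en-1-yl)-6-{2-[4-(triisopropylsilyloxy)phenyl]ethyl}benzoate | COC(=O)c1c(CCc2ccc(O[Si](C(C)C)(C(C)C)C(C)C)cc2)cc(OC/C(C)=C/COC(C)=O)c(CC=C)c1O | intermediate
16 | methyl 5-(1-acetoxy-3-methylbut-3-en-2-yl)-2,4-dihydroxy-3-(prop-2-en-1-yl)-6-{2-[4-(triisopropylsilyloxy)phenyl]ethyl}benzoate (racemic) | COC(=O)c1c(CCc2ccc(O[Si](C(C)C)(C(C)C)C(C)C)cc2)c(C(COC(C)=O)C(C)=C)c(O)c(CC=C)c1O | intermediate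
17 | methyl 3-(acetoxymethyl)-6-hydroxy-2,2-dimethyl-7-(prop-2-en-1-yl)-4-{2-[4-(triisopropylsilyloxy)phenyl]ethyl}-2,3-dihydro-1-benzofuran-5-carboxylate (racemic) | COC(=O)c1c(O)c(CC=C)c2OC(C)(C)C(COC(C)=O)c2c1CCc1ccc(O[Si](C(C)C)(C(C)C)C(C)C)cc1 | intermediate
18 | methyl 6-hydroxy-3-(hydroxymethyl)-2,2-dimethyl-7-(prop-2-en-1-yl)-4-{2-[4-(triisopropylsilyloxy)phenyl]ethyl}-2,3-dihydro-1-benzofuran-5-carboxylate (racemic) | COC(=O)c1c(O)c(CC=C)c2OC(C)(C)C(CO)c2c1CCc1ccc(O[Si](C(C)C)(C(C)C)C(C)C)cc1 | intermediate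
19 | trifluoromethanesulfonic anhydride | O=S(=O)(OS(=O)(=O)C(F)(F)F)C(F)(F)F | starting material
20 | primary triflate of 18 (racemic) | COC(=O)c1c(O)c(CC=C)c2OC(C)(C)C(COS(=O)(=O)C(F)(F)F)c2c1CCc1ccc(O[Si](C(C)C)(C(C)C)C(C)C)cc1 | intermediate
21 | methyl 7-hydroxy-2,2-dimethyl-8-(prop-2-en-1-yl)-5-{2-[4-(triisopropylsilyloxy)phenyl]ethyl}-2H-chromene-6-carboxylate | COC(=O)c1c(O)c(CC=C)c2OC(C)(C)C=Cc2c1CCc1ccc(O[Si](C(C)C)(C(C)C)C(C)C)cc1 | intermediate
22 | 2-methylbut-2-ene | CC=C(C)C | starting material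
23 | methyl 7-hydroxy-2,2-dimethyl-8-(3-methylbut-2-en-1-yl)-5-{2-[4-(triisopropylsilyloxy)phenyl]ethyl}-2H-chromene-6-carboxylate | COC(=O)c1c(O)c(CC=C(C)C)c2OC(C)(C)C=Cc2c1CCc1ccc(O[Si](C(C)C)(C(C)C)C(C)C)cc1 | intermediate
24 | methyl 7-hydroxy-5-[2-(4-hydroxyphenyl)ethyl]-2,2-dimethyl-8-(3-methylbut-2-en-1-yl)-2H-chromene-6-carboxylate | COC(=O)c1c(O)c(CC=C(C)C)c2OC(C)(C)C=Cc2c1CCc1ccc(O)cc1 | target

**Step count and risks**
Total step count: 11. Longest linear sequence: 9 steps (2, 3, 4, 5, 7, 8, 9, 10, 11).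

The three steps most likely to fail:

Step 9 (key step). The cation may be diverted: a 1,2-hydride shift to the tertiary benzylic position would end in an exocyclic alkene, a methyl or oxygen shift in the chroman-3-yl cation would give a rearranged or re-contracted ring, and the phenol may be triflated in place of the alcohol. The fallback keeps the ring expansion but runs it through a radical. It sets out from 18 and comes back at 21. An Appel iodination (I2, PPh3, imidazole) should give methyl 6-hydroxy-3-(iodomethyl)-2,2-dimethyl-7-(prop-2-en-1-yl)-4-{2-[4-(triisopropylsilyloxy)phenyl]ethyl}-2,3-dihydro-1-benzofuran-5-carboxylate F1. Slow addition of Bu3SnH with AIBN in toluene at 100 °C should let the primary radical undergo the neophyl 1,2-aryl shift before it is reduced, giving methyl 7-hydroxy-2,2-dimethyl-8-(prop-2-en-1-yl)-5-{2-[4-(triisopropylsilyloxy)phenyl]ethyl}chromane-6-carboxylate F2. Dehydrogenation at the benzylic position para to the phenol with DDQ in dioxane at 80 °C should then give 21.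

Step 8. At 180 °C the rearranged side chain may isomerise further (abnormal Claisen rearrangement), and in the acid stage alkene migration or participation of the acetate may compete with the 5-exo ring closure. The fallback builds the five-membered ring by palladium catalysis. It sets out from 11 and comes back at 23. Iodination at the only free ring position (N-iodosuccinimide, MeCN, 0 °C) should give methyl 2,4-dihydroxy-5-iodo-3-(prop-2-en-1-yl)-6-{2-[4-(triisopropylsilyloxy)phenyl]ethyl}benzoate F3. Heteroannulation with 3-methylbuta-1,2-diene (Pd(OAc)2, Bu4NCl, Na2CO3, DMF, 80 °C; phenoxide attack at the more substituted allyl terminus) should give methyl 6-hydroxy-2,2-dimethyl-3-methylidene-7-(prop-2-en-1-yl)-4-{2-[4-(triisopropylsilyloxy)phenyl]ethyl}-2,3-dihydro-1-benzofuran-5-carboxylate F4. Cross-metathesis with 2-methylbut-2-ene, as in step 10, should give methyl 6-hydroxy-2,2-dimethyl-3-methylidene-7-(3-methylbut-2-en-1-yl)-4-{2-[4-(triisopropylsilyloxy)phenyl]ethyl}-2,3-dihydro-1-benzofuran-5-carboxylate F5. Hydroboration of the 1,1-disubstituted alkene with 9-BBN and oxidation with NaBO3 should give methyl 6-hydroxy-3-(hydroxymethyl)-2,2-dimethyl-7-(3-methylbut-2-en-1-yl)-4-{2-[4-(triisopropylsilyloxy)phenyl]ethyl}-2,3-dihydro-1-benzofuran-5-carboxylate F6. Under the conditions of step 9 this should pass through methyl 6-hydroxy-2,2-dimethyl-7-(3-methylbut-2-en-1-yl)-4-{2-[4-(triisopropylsilyloxy)phenyl]ethyl}-3-{[(trifluoromethanesulfonyl)oxy]methyl}-2,3-dihydro-1-benzofuran-5-carboxylate F7, formed in the flask, and expand directly to 23.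

Step 5. The allyl group may migrate to the other ortho position (C5), which would lose the regiocontrol of every later step. The fallback rearranges from the C2 oxygen, whose only free ortho position is C3. It sets out from 1 and comes back at 11. Selective protection of the C4 phenol (MOMCl, iPr2NEt) should give methyl 2-hydroxy-4-(methoxymethoxy)-6-methylbenzoate F8. Allylation of the chelated phenol (allyl bromide, K2CO3, DMF, 60 °C) should give methyl 4-(methoxymethoxy)-6-methyl-2-(prop-2-en-1-yloxy)benzoate F9. Claisen rearrangement at 190 °C should give methyl 2-hydroxy-4-(methoxymethoxy)-6-methyl-3-(prop-2-en-1-yl)benzoate F10. Lateral alkylation with 8 as in step 4 should give methyl 2-hydroxy-4-(methoxymethoxy)-3-(prop-2-en-1-yl)-6-{2-[4-(triisopropylsilyloxy)phenyl]ethyl}benzoate F11, and mild acid (HCl, MeOH, 23 °C) should remove the acetal to give 11.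

**Further compounds**
F1 | step 9 | methyl 6-hydroxy-3-(iodomethyl)-2,2-dimethyl-7-(prop-2-en-1-yl)-4-{2-[4-(triisopropylsilyloxy)phenyl]ethyl}-2,3-dihydro-1-benzofuran-5-carboxylate | COC(=O)c1c(O)c(CC=C)c2OC(C)(C)C(CI)c2c1CCc1ccc(O[Si](C(C)C)(C(C)C)C(C)C)cc1
F2 | step 9 | methyl 7-hydroxy-2,2-dimethyl-8-(prop-2-en-1-yl)-5-{2-[4-(triisopropylsilyloxy)phenyl]ethyl}chromane-6-carboxylate | COC(=O)c1c(O)c(CC=C)c2OC(C)(C)CCc2c1CCc1ccc(O[Si](C(C)C)(C(C)C)C(C)C)cc1
F3 | step 8 | methyl 2,4-dihydroxy-5-iodo-3-(prop-2-en-1-yl)-6-{2-[4-(triisopropylsilyloxy)phenyl]ethyl}benzoate | COC(=O)c1c(CCc2ccc(O[Si](C(C)C)(C(C)C)C(C)C)cc2)c(I)c(O)c(CC=C)c1O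
F4 | step 8 | methyl 6-hydroxy-2,2-dimethyl-3-methylidene-7-(prop-2-en-1-yl)-4-{2-[4-(triisopropylsilyloxy)phenyl]ethyl}-2,3-dihydro-1-benzofuran-5-carboxylate | COC(=O)c1c(O)c(CC=C)c2OC(C)(C)C(=C)c2c1CCc1ccc(O[Si](C(C)C)(C(C)C)C(C)C)cc1
F5 | step 8 | methyl 6-hydroxy-2,2-dimethyl-3-methylidene-7-(3-methylbut-2-en-1-yl)-4-{2-[4-(triisopropylsilyloxy)phenyl]ethyl}-2,3-dihydro-1-benzofuran-5-carboxylate | COC(=O)c1c(O)c(CC=C(C)C)c2OC(C)(C)C(=C)c2c1CCc1ccc(O[Si](C(C)C)(C(C)C)C(C)C)cc1
F6 | step 8 | methyl 6-hydroxy-3-(hydroxymethyl)-2,2-dimethyl-7-(3-methylbut-2-en-1-yl)-4-{2-[4-(triisopropylsilyloxy)phenyl]ethyl}-2,3-dihydro-1-benzofuran-5-carboxylate | COC(=O)c1c(O)c(CC=C(C)C)c2OC(C)(C)C(CO)c2c1CCc1ccc(O[Si](C(C)C)(C(C)C)C(C)C)cc1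
F7 | step 8 | methyl 6-hydroxy-2,2-dimethyl-7-(3-methylbut-2-en-1-yl)-4-{2-[4-(triisopropylsilyloxy)phenyl]ethyl}-3-{[(trifluoromethanesulfonyl)oxy]methyl}-2,3-dihydro-1-benzofuran-5-carboxylate | COC(=O)c1c(O)c(CC=C(C)C)c2OC(C)(C)C(COS(=O)(=O)C(F)(F)F)c2c1CCc1ccc(O[Si](C(C)C)(C(C)C)C(C)C)cc1
F8 | step 5 | methyl 2-hydroxy-4-(methoxymethoxy)-6-methylbenzoate | COCOc1cc(C)c(C(=O)OC)c(O)c1
F9 | step 5 | methyl 4-(methoxymethoxy)-6-methyl-2-(prop-2-en-1-yloxy)benzoate | COCOc1cc(C)c(C(=O)OC)c(OCC=C)c1
F10 | step 5 | methyl 2-hydroxy-4-(methoxymethoxy)-6-methyl-3-(prop-2-en-1-yl)benzoate | COCOc1cc(C)c(C(=O)OC)c(O)c1CC=C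
F11 | step 5 | methyl 2-hydroxy-4-(methoxymethoxy)-3-(prop-2-en-1-yl)-6-{2-[4-(triisopropylsilyloxy)phenyl]ethyl}benzoate | COCOc1cc(CCc2ccc(O[Si](C(C)C)(C(C)C)C(C)C)cc2)c(C(=O)OC)c(O)c1CC=C
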